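**Assumption:** the target is drawn as one enol tautomer of a β-triketone and is made as the equilibrating tautomer set; metal enolates formed by simple deprotonation of a numbered compound are counted as that compound; the acetal carbon of the 1-ethoxyethyl (EE) group is an inconsequential 1:1 epimer mixture and is left undefined in SMILES.

## Retrosynthetic overview

1. The single ring is formed once, by the Claisen (Dieckmann) closure of a linear 3,5,7-triketo ester, the same C6→C1 closure that the acylphloroglucinol synthase performs on its tetraketide.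
2. The gem-diprenyl carbon is built into the chain before cyclization: dimethyl malonate (1) + prenyl bromide (2) → diester 3; the dianion of 5-methylhexane-2,4-dione (4) is acylated by 3 to tetraketide ester 5, which closes in the same flask to the dearomatized ring 6.
3. Side chain: C2' comes from the chiral pool, methyl (S)-2-hydroxy-3-methylbutanoate (7) → EE ether 8 → aldehyde 9.
4. Last C–C bond (ring C4–C1'): chelation-controlled addition of the magnesium dienolate of 6 to 9 sets C1' (syn) and gives 10; acidic work-up releases the target 11.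

## Route

**Step 1**
Reactants: 1 dimethyl malonate; 2 1-bromo-3-methylbut-2-ene (prenyl bromide, 2.3 equiv)
Product: 3 dimethyl 2,2-bis(3-methylbut-2-en-1-yl)malonate
Conditions: NaH (2.4 equiv), THF/DMF 4:1, 0 °C → rt, 12 h
Reagents that add atoms: none
Why: Double SN2 C-alkylation of the malonate enolate (malonic ester alkylation) with a reactive allylic bromide runs cleanly to the gem-dialkyl diester because the mono-alkylated malonate is still acidic; no stereocenter is formed.

**Step 2**
Reactants: 4 5-methylhexane-2,4-dione (1.1 equiv); 3 dimethyl 2,2-bis(3-methylbut-2-en-1-yl)malonate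
Product: 6 3,5-dihydroxy-2-(2-methylpropanoyl)-6,6-bis(3-methylbut-2-en-1-yl)cyclohexa-2,4-dien-1-one, via linear triketo ester 5 (not isolated)
Conditions: LiN(iPr)2 (3.3 equiv), THF, –78 → 0 °C; add 3, 0 °C → rt; then 65 °C, 12 h; 1 M aq. HCl work-up
Reagents that add atoms: none
Why: Proposed new method: the kinetic 1,3-dianion of 4 (deprotonated at C3 and at the terminal CH3, not at the isopropyl CH) is C-acylated at its terminal carbon by one ester group of 3 (Claisen acylation of a β-diketone dianion by an ester, the closest known reaction type) to give tetraketide ester 5, whose doubly stabilized C6 carbanion then attacks the remaining ester in a 6-exo-trig Dieckmann closure that copies the biosynthetic C6→C1 Claisen cyclization, the quaternary C2 excluding the aldol mode and aromatization, and the strongly acidic triketone product, held as its dilithium salt, drawing reversible O-acylation (pyranone) by-products over to the C-acylated ring; no stereocenter is formed.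

**Step 3**
Reactants: 7 methyl (S)-2-hydroxy-3-methylbutanoate
Product: 8 methyl (2S)-2-(1-ethoxyethoxy)-3-methylbutanoate
Conditions: ethyl vinyl ether (3 equiv), pyridinium p-toluenesulfonate (5 mol %), CH2Cl2, 0 °C → rt
Reagents that add atoms: ethyl vinyl ether, C=COCC
Why: Acid-catalysed addition of the alcohol to the enol ether (acetal protection as the EE ether) is too mild to epimerize the α-center, which is carried unchanged from the L-valine-derived chiral pool and becomes C2' (S) of the target.

**Step 4**
Reactants: 8 methyl (2S)-2-(1-ethoxyethoxy)-3-methylbutanoate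
Product: 9 (2S)-2-(1-ethoxyethoxy)-3-methylbutanal
Conditions: iBu2AlH (1.1 equiv), CH2Cl2, –78 °C, 1 h; aq. KNaC4H4O6 work-up; used crude
Reagents that add atoms: none
Why: Partial ester reduction with iBu2AlH stops at the aldehyde because the aluminium-bound tetrahedral hemiacetal, chelated by the α-alkoxy oxygen, survives at –78 °C until work-up; the α-stereocenter is untouched.

**Step 5**
Reactants: 6 3,5-dihydroxy-2-(2-methylpropanoyl)-6,6-bis(3-methylbut-2-en-1-yl)cyclohexa-2,4-dien-1-one; 9 (2S)-2-(1-ethoxyethoxy)-3-methylbutanal (1.3 equiv)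
Product: 11 3,5-dihydroxy-4-[(1S,2S)-1,2-dihydroxy-3-methylbutyl]-2-(2-methylpropanoyl)-6,6-bis(3-methylbut-2-en-1-yl)cyclohexa-2,4-dien-1-one, via EE-protected adduct 10 (not isolated)
Conditions: EtMgBr (2.0 equiv), CH2Cl2, –20 °C, Ar; then 9, –40 → 0 °C; then 0.5 M aq. HCl/THF, rt, 1 h
Reagents that add atoms: none
Why: Proposed new method: the bis(bromomagnesium) dienolate of 6 adds through its only C–H nucleophilic carbon (C4) to the aldehyde in an aldol-type hydroxyalkylation (closest known reaction type: ortho-specific addition of bromomagnesium phenolates to chiral α-alkoxy aldehydes) via a Cram chelate in which magnesium bridges the aldehyde oxygen and the α-acetal oxygen of 9, so that C4 arrives on the face opposite the isopropyl group and gives the 1'S (syn) carbinol next to the 2'S center, the magnesium-chelated aldolate resisting dehydration at low temperature, and the dilute-acid work-up then hydrolyses the EE acetal.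

## Compound list

1 | dimethyl malonate | COC(=O)CC(=O)OC | starting material
2 | 1-bromo-3-methylbut-2-ene (prenyl bromide) | CC(C)=CCBr | starting material
3 | dimethyl 2,2-bis(3-methylbut-2-en-1-yl)malonate | COC(=O)C(CC=C(C)C)(CC=C(C)C)C(=O)OC | intermediate
4 | 5-methylhexane-2,4-dione | CC(=O)CC(=O)C(C)C | starting material
5 | methyl 8-methyl-2,2-bis(3-methylbut-2-en-1-yl)-3,5,7-trioxononanoate (linear triketo ester, not isolated) | COC(=O)C(CC=C(C)C)(CC=C(C)C)C(=O)CC(=O)CC(=O)C(C)C | intermediate
6 | 3,5-dihydroxy-2-(2-methylpropanoyl)-6,6-bis(3-methylbut-2-en-1-yl)cyclohexa-2,4-dien-1-one | CC(C)=CCC1(CC=C(C)C)C(=O)C(C(=O)C(C)C)=C(O)C=C1O | intermediate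
7 | methyl (S)-2-hydroxy-3-methylbutanoate | COC(=O)[C@@H](O)C(C)C | starting material
8 | methyl (2S)-2-(1-ethoxyethoxy)-3-methylbutanoate | COC(=O)[C@@H](OC(C)OCC)C(C)C | intermediate
9 | (2S)-2-(1-ethoxyethoxy)-3-methylbutanal | O=C[C@@H](OC(C)OCC)C(C)C | intermediate
10 | 4-[(1S,2S)-2-(1-ethoxyethoxy)-1-hydroxy-3-methylbutyl]-3,5-dihydroxy-2-(2-methylpropanoyl)-6,6-bis(3-methylbut-2-en-1-yl)cyclohexa-2,4-dien-1-one (not isolated) | CC(C)=CCC1(CC=C(C)C)C(=O)C(C(=O)C(C)C)=C(O)C([C@H](O)[C@@H](OC(C)OCC)C(C)C)=C1O | intermediate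
11 | 3,5-dihydroxy-4-[(1S,2S)-1,2-dihydroxy-3-methylbutyl]-2-(2-methylpropanoyl)-6,6-bis(3-methylbut-2-en-1-yl)cyclohexa-2,4-dien-1-one | CC(C)=CCC1(CC=C(C)C)C(=O)C(C(=O)C(C)C)=C(O)C([C@H](O)[C@@H](O)C(C)C)=C1O | target

## Step count and risks

Total step count: 5. Longest linear sequence: 3 steps (1 → 2 → 5, or 3 → 4 → 5).

**Step 2 (one-pot Claisen/Dieckmann cascade).** The hindered ester of 3 may be attacked slowly, the dianion may react with both ester groups, or O-cyclization to a pyranone may win. The fallback sets out from 3 and comes back at 5. One ester of 3 is saponified (KOH, 1.0 equiv, MeOH/H2O) to the half-ester 2-(methoxycarbonyl)-5-methyl-2-(3-methylbut-2-en-1-yl)hex-4-enoic acid F1. F1 is activated with carbonyldiimidazole to the acyl imidazolide methyl 2-(1H-imidazole-1-carbonyl)-5-methyl-2-(3-methylbut-2-en-1-yl)hex-4-enoate F2. F2 acylates the dilithium dianion of 4 at –78 °C, where the far more reactive, mono-functional acyl donor gives 5 as an isolated compound. 5 is then closed to 6 in a separate operation with NaOMe in MeOH at reflux.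

**Step 4 (partial reduction).** Over-reduction to the alcohol or erosion of the α-center of the aldehyde on handling is possible. The fallback sets out from 8 and comes back at 9. 8 is reduced completely with LiAlH4 to (2S)-2-(1-ethoxyethoxy)-3-methylbutan-1-ol F3, which is oxidized with SO3·pyridine/DMSO/iPr2NEt at 0 °C to 9 immediately before use.

**Step 5 (late aldol).** The adduct may dehydrate to the alkylidene trione and take up a second molecule of 6, the aldol may revert, or the syn:anti ratio may be modest. The fallback sets out from 4 and 9 and comes back at 11; it moves the C4–C1' bond formation ahead of ring formation.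
- The dilithium dianion of 4 is added at –78 °C to 9 precomplexed with MgBr2·OEt2, an irreversible chelation-controlled aldol with no dehydration pathway, giving (7S,8S)-8-(1-ethoxyethoxy)-7-hydroxy-2,9-dimethyldecane-3,5-dione F4; any anti epimer is separated at this simple stage.
- Silylation (Et3SiCl, imidazole) gives (7S,8S)-8-(1-ethoxyethoxy)-2,9-dimethyl-7-(triethylsilyloxy)decane-3,5-dione F5.
- The dianion of F5 is acylated by 3 under the conditions of step 2 to methyl 4-[(1S,2S)-2-(1-ethoxyethoxy)-3-methyl-1-(triethylsilyloxy)butyl]-8-methyl-2,2-bis(3-methylbut-2-en-1-yl)-3,5,7-trioxononanoate F6 (not isolated).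
- F6 closes to 4-[(1S,2S)-2-(1-ethoxyethoxy)-3-methyl-1-(triethylsilyloxy)butyl]-3,5-dihydroxy-2-(2-methylpropanoyl)-6,6-bis(3-methylbut-2-en-1-yl)cyclohexa-2,4-dien-1-one F7.
- 0.5 M aq. HCl/THF removes both protecting groups to give 11.

## Further compounds

F1 | step 2 | 2-(methoxycarbonyl)-5-methyl-2-(3-methylbut-2-en-1-yl)hex-4-enoic acid | COC(=O)C(CC=C(C)C)(CC=C(C)C)C(=O)O
F2 | step 2 | methyl 2-(1H-imidazole-1-carbonyl)-5-methyl-2-(3-methylbut-2-en-1-yl)hex-4-enoate | COC(=O)C(CC=C(C)C)(CC=C(C)C)C(=O)n1ccnc1
F3 | step 4 | (2S)-2-(1-ethoxyethoxy)-3-methylbutan-1-ol | OC[C@@H](OC(C)OCC)C(C)C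
F4 | step 5 | (7S,8S)-8-(1-ethoxyethoxy)-7-hydroxy-2,9-dimethyldecane-3,5-dione | CC(C)C(=O)CC(=O)C[C@H](O)[C@@H](OC(C)OCC)C(C)C
F5 | step 5 | (7S,8S)-8-(1-ethoxyethoxy)-2,9-dimethyl-7-(triethylsilyloxy)decane-3,5-dione | CC(C)C(=O)CC(=O)C[C@H](O[Si](CC)(CC)CC)[C@@H](OC(C)OCC)C(C)C
F6 | step 5 | methyl 4-[(1S,2S)-2-(1-ethoxyethoxy)-3-methyl-1-(triethylsilyloxy)butyl]-8-methyl-2,2-bis(3-methylbut-2-en-1-yl)-3,5,7-trioxononanoate | COC(=O)C(CC=C(C)C)(CC=C(C)C)C(=O)C(C(=O)CC(=O)C(C)C)[C@H](O[Si](CC)(CC)CC)[C@@H](OC(C)OCC)C(C)C
F7 | step 5 | 4-[(1S,2S)-2-(1-ethoxyethoxy)-3-methyl-1-(triethylsilyloxy)butyl]-3,5-dihydroxy-2-(2-methylpropanoyl)-6,6-bis(3-methylbut-2-en-1-yl)cyclohexa-2,4-dien-1-one | CC(C)=CCC1(CC=C(C)C)C(=O)C(C(=O)C(C)C)=C(O)C([C@H](O[Si](CC)(CC)CC)[C@@H](OC(C)OCC)C(C)C)=C1O
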